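**Plan**

- Retrosynthesis: the C1 carbonyl oxygen is removed first (phenol-to-quinone oxidation) and the ring is taken down to a cyclohexane-1,3-dione. Its C1–C6 and C2–C3 bonds are then cut to give dimethyl malonate and an open-chain enone. The enone is cut at C5=C6 (olefination), at C4–C5 (phosphonate acylation) and at the bond from indole A C2 to its quaternary carbon (reverse prenylation).
- Feature used: number the quinone ring C1(=O), C2(OH), C3 (indole A, the 2-(2-methylbut-3-en-2-yl)indol-3-yl group), C4(=O), C5 (prenyl), C6 (indole B, the plain indol-3-yl group). The oxygens on C2 and C4 sit 1,3 to each other around C3, so the ring is the oxidised form of a 2-arylcyclohexane-1,3-dione, and C1 can enter as the malonate CH and be oxygenated last.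
- Forward: indole A is reverse-prenylated, the C3–C6 chain is joined by acylation and olefination, the single carbocycle is closed by Michael–Claisen annulation, and decarboxylation, dehydrogenation and C1 oxygenation finish the synthesis.
- Stereochemistry: the target has no stereocentre; the sp3 centres formed in the annulation are all erased on aromatisation.

Key step: step 6

Remark: the hydroxyquinone is drawn and made as the 2-hydroxy-1,4-dione tautomer. B-prenyl-9-BBN is not an article of commerce and is made in the reaction vessel from 9-BBN and 3-methylbuta-1,2-diene.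

**Route**

Step 1
Reactants: 1 methyl indole-3-acetate
Product: 3 methyl 2-[2-(2-methylbut-3-en-2-yl)-1H-indol-3-yl]acetate, via 3-chloroindolenine 2 (not isolated)
Conditions: t-BuOCl, Et3N, THF, −78 °C; then B-prenyl-9-BBN (from 9-BBN and 3-methylbuta-1,2-diene, THF, rt), −78 °C → rt; aq. NaHCO3
Reagents that add atoms: B-prenyl-9-BBN, CC(C)=CCB1C2CCCC1CCC2 (made in the flask from 3-methylbuta-1,2-diene, CC(C)=C=C, and 9-BBN, B1C2CCCC1CCC2); tert-butyl hypochlorite, CC(C)(C)OCl (its chlorine is in 2 only)
Why: Chlorination at indole C3 gives the 3-chloroindolenine, whose C=N carbon takes the prenyl group from boron through a six-membered allyl-transfer transition state with allylic transposition (reverse prenylation of 3-substituted indoles), and loss of HCl restores the indole with the 1,1-dimethylallyl group at C2.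

Step 2
Reactants: 4 5-bromo-2-methylpent-2-ene
Product: 5 diethyl (4-methylpent-3-en-1-yl)phosphonate
Conditions: P(OEt)3 (neat, excess), 150 °C, EtBr distilled off
Reagents that add atoms: triethyl phosphite, CCOP(OCC)OCC
Why: Michaelis–Arbuzov reaction of an unhindered primary bromide, with the trisubstituted alkene as a spectator.

Step 3
Reactants: 5 diethyl (4-methylpent-3-en-1-yl)phosphonate; 3 methyl 2-[2-(2-methylbut-3-en-2-yl)-1H-indol-3-yl]acetate
Product: 6 diethyl {6-methyl-1-[2-(2-methylbut-3-en-2-yl)-1H-indol-3-yl]-2-oxohept-5-en-3-yl}phosphonate (racemic)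
Conditions: 5 (3.1 equiv), n-BuLi (3.0 equiv), THF, −78 °C; then 3, −78 → −20 °C; aq. NH4Cl
Reagents that add atoms: none
Why: Acylation of an α-lithiated alkylphosphonate by a methyl ester is the standard β-ketophosphonate synthesis, and the extra equivalents of carbanion cover the indole N–H and the acidic product, whose enolate shields the ketone from a second addition.

Step 4
Reactants: 7 indole-3-carboxaldehyde
Product: 8 1-tosylindole-3-carbaldehyde
Conditions: TsCl, Et3N, DMAP (cat.), CH2Cl2, 0 °C → rt
Reagents that add atoms: p-toluenesulfonyl chloride, Cc1ccc(S(=O)(=O)Cl)cc1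
Why: N-sulfonylation of an indole whose N–H is acidified by the 3-formyl group; the sulfonyl group later keeps the enone carbon C6 electrophilic.

Step 5
Reactants: 6 diethyl {6-methyl-1-[2-(2-methylbut-3-en-2-yl)-1H-indol-3-yl]-2-oxohept-5-en-3-yl}phosphonate; 8 1-tosylindole-3-carbaldehyde
Product: 9 (3E)-6-methyl-1-[2-(2-methylbut-3-en-2-yl)-1H-indol-3-yl]-3-[(1-tosylindol-3-yl)methylidene]hept-5-en-2-one
Conditions: LiCl, DBU, MeCN, rt → 45 °C
Reagents that add atoms: none
Why: Horner–Wadsworth–Emmons olefination under Masamune–Roush conditions, where the lithium-chelated ketophosphonate is deprotonated by an amidine base that does not attack the labile N-sulfonyl group of the 3-formylindole; the trisubstituted E-enone is expected under thermodynamic control, and its geometry does not matter for the next step.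

Step 6
Reactants: 9 (3E)-6-methyl-1-[2-(2-methylbut-3-en-2-yl)-1H-indol-3-yl]-3-[(1-tosylindol-3-yl)methylidene]hept-5-en-2-one; 10 dimethyl malonate
Product: 12 methyl 3-[2-(2-methylbut-3-en-2-yl)-1H-indol-3-yl]-5-(3-methylbut-2-en-1-yl)-2,4-dioxo-6-(1-tosylindol-3-yl)cyclohexane-1-carboxylate (diastereomer and enol mixture), via keto diester 11 (not isolated)
Conditions: 10 (2 equiv), KOt-Bu (0.3 equiv), t-BuOH/THF, 0 °C → rt; then KOt-Bu (3 equiv), 50 °C; 1 M HCl to pH 4, 0 °C
Reagents that add atoms: none
Why: Potassium dimethyl malonate adds to C6, the β-carbon of enone 9, forming C1–C6 and the keto diester 11; the added KOt-Bu then enolises the ketone toward the indolylmethyl carbon C3, which acylates one malonate ester to form C2–C3 with loss of methoxide. This is the Michael–Claisen synthesis of cyclohexane-1,3-diones from enones and malonates, the reaction type behind dimedone. The ring closes as a 6-(enolendo)-exo-trig Claisen (Dieckmann-type) acylation, and deprotonation of the new β-diketone makes closure irreversible and pulls the reversible Michael step forward. The sp3 centres created at C1, C3, C5 and C6 are under no control and equilibrate in base; none is kept, because all four carbons become sp2 in the arene. The selectivity needed is conjugate addition at C6 ahead of deprotonation at C3 or at the doubly allylic prenyl CH2: the N-sulfonyl group shuts off donation from the indole B nitrogen and keeps C6 electrophilic, and the Michael stage is run with substoichiometric alkoxide so that malonate anion is the strongest base present. Regiochemistry of closure is fixed by the substrate, since only the C3 enolate can reach an ester through a six-membered transition state, whereas the C5 enolate would have to form a four-membered ring.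

Step 7
Reactants: 12 methyl 3-[2-(2-methylbut-3-en-2-yl)-1H-indol-3-yl]-5-(3-methylbut-2-en-1-yl)-2,4-dioxo-6-(1-tosylindol-3-yl)cyclohexane-1-carboxylate
Product: 14 5-(1H-indol-3-yl)-2-[2-(2-methylbut-3-en-2-yl)-1H-indol-3-yl]-4-(3-methylbut-2-en-1-yl)cyclohexane-1,3-dione, via keto acid 13 (not isolated)
Conditions: 2 M aq. NaOH, 1,4-dioxane, 90 °C; then 2 M HCl to pH 3, 50 °C
Reagents that add atoms: sodium hydroxide, [Na+].[OH-] (its oxygen is in 13 only and leaves as CO2)
Why: Hydroxide saponifies the ester and attacks sulfur of the N-sulfonylindole while the dione is protected as its enolate from retro-Claisen cleavage, and on acidification the vinylogous β-keto acid loses CO2, as in the closing stage of the dimedone synthesis; methanol is avoided so that no methyl tosylate can form and alkylate the anions.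

Step 8
Reactants: 14 5-(1H-indol-3-yl)-2-[2-(2-methylbut-3-en-2-yl)-1H-indol-3-yl]-4-(3-methylbut-2-en-1-yl)cyclohexane-1,3-dione
Product: 15 5-(1H-indol-3-yl)-2-[2-(2-methylbut-3-en-2-yl)-1H-indol-3-yl]-4-(3-methylbut-2-en-1-yl)benzene-1,3-diol
Conditions: DDQ (1.05 equiv), 1,4-dioxane, 10 °C → rt
Reagents that add atoms: none
Why: DDQ dehydrogenation of a cyclohexane-1,3-dione to a resorcinol, here helped because the hydride at C6 is an indol-3-ylmethine hydrogen allylic to the dienol, so that hydride loss, loss of the C1 proton and tautomerisation give the arene; a single equivalent at low temperature is meant to spare the o-prenylphenol that is formed.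

Step 9
Reactants: 15 5-(1H-indol-3-yl)-2-[2-(2-methylbut-3-en-2-yl)-1H-indol-3-yl]-4-(3-methylbut-2-en-1-yl)benzene-1,3-diol
Product: 16 2-hydroxy-6-(1H-indol-3-yl)-3-[2-(2-methylbut-3-en-2-yl)-1H-indol-3-yl]-5-(3-methylbut-2-en-1-yl)cyclohexa-2,5-diene-1,4-dione (target)
Conditions: Co(salen) (N,N'-bis(salicylidene)ethylenediaminocobalt, divalent cobalt, 15 mol %), O2 (1 atm), DMF, rt
Reagents that add atoms: dioxygen, O=O
Why: Co(salen)-catalysed aerobic oxidation of a 2,6-disubstituted phenol with a free para position to the p-benzoquinone, in which the phenoxyl radical of the C4 hydroxyl is oxygenated at C1, the only unsubstituted ring carbon, and the C2 hydroxyl is kept to give the 2-hydroxy-1,4-quinone.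

**Compound list**

1 | methyl indole-3-acetate | COC(=O)Cc1c[nH]c2ccccc12 | starting material
2 | methyl 2-(3-chloro-3H-indol-3-yl)acetate (racemic 3-chloroindolenine) | COC(=O)CC1(Cl)C=Nc2ccccc12 | intermediate (not isolated)
3 | methyl 2-[2-(2-methylbut-3-en-2-yl)-1H-indol-3-yl]acetate | COC(=O)Cc1c(C(C)(C)C=C)[nH]c2ccccc12 | intermediate
4 | 5-bromo-2-methylpent-2-ene | CC(C)=CCCBr | starting material
5 | diethyl (4-methylpent-3-en-1-yl)phosphonate | CCOP(=O)(CCC=C(C)C)OCC | intermediate
6 | diethyl {6-methyl-1-[2-(2-methylbut-3-en-2-yl)-1H-indol-3-yl]-2-oxohept-5-en-3-yl}phosphonate (racemic) | CCOP(=O)(OCC)C(CC=C(C)C)C(=O)Cc1c(C(C)(C)C=C)[nH]c2ccccc12 | intermediate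
7 | indole-3-carboxaldehyde | O=Cc1c[nH]c2ccccc12 | starting material
8 | 1-tosylindole-3-carbaldehyde | Cc1ccc(S(=O)(=O)n2cc(C=O)c3ccccc32)cc1 | intermediate
9 | (3E)-6-methyl-1-[2-(2-methylbut-3-en-2-yl)-1H-indol-3-yl]-3-[(1-tosylindol-3-yl)methylidene]hept-5-en-2-one | O=C(Cc1c(C(C)(C)C=C)[nH]c2ccccc12)/C(CC=C(C)C)=C/c1cn(S(=O)(=O)c2ccc(C)cc2)c2ccccc12 | intermediate
10 | dimethyl malonate | COC(=O)CC(=O)OC | starting material
11 | dimethyl 2-{2-(3-methylbut-2-en-1-yl)-4-[2-(2-methylbut-3-en-2-yl)-1H-indol-3-yl]-3-oxo-1-(1-tosylindol-3-yl)butyl}malonate (diastereomer mixture, present as its potassium enolate) | COC(=O)C(C(=O)OC)C(c1cn(S(=O)(=O)c2ccc(C)cc2)c2ccccc12)C(CC=C(C)C)C(=O)Cc1c(C(C)(C)C=C)[nH]c2ccccc12 | intermediate (not isolated)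
12 | methyl 3-[2-(2-methylbut-3-en-2-yl)-1H-indol-3-yl]-5-(3-methylbut-2-en-1-yl)-2,4-dioxo-6-(1-tosylindol-3-yl)cyclohexane-1-carboxylate (diastereomer mixture) | COC(=O)C1C(=O)C(c2c(C(C)(C)C=C)[nH]c3ccccc23)C(=O)C(CC=C(C)C)C1c1cn(S(=O)(=O)c2ccc(C)cc2)c2ccccc12 | intermediate
13 | 6-(1H-indol-3-yl)-3-[2-(2-methylbut-3-en-2-yl)-1H-indol-3-yl]-5-(3-methylbut-2-en-1-yl)-2,4-dioxocyclohexane-1-carboxylic acid (diastereomer mixture) | OC(=O)C1C(=O)C(c2c(C(C)(C)C=C)[nH]c3ccccc23)C(=O)C(CC=C(C)C)C1c1c[nH]c2ccccc12 | intermediate (not isolated)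
14 | 5-(1H-indol-3-yl)-2-[2-(2-methylbut-3-en-2-yl)-1H-indol-3-yl]-4-(3-methylbut-2-en-1-yl)cyclohexane-1,3-dione (diastereomer mixture) | O=C1CC(c2c[nH]c3ccccc23)C(CC=C(C)C)C(=O)C1c1c(C(C)(C)C=C)[nH]c2ccccc12 | intermediate
15 | 5-(1H-indol-3-yl)-2-[2-(2-methylbut-3-en-2-yl)-1H-indol-3-yl]-4-(3-methylbut-2-en-1-yl)benzene-1,3-diol | Oc1cc(-c2c[nH]c3ccccc23)c(CC=C(C)C)c(O)c1-c1c(C(C)(C)C=C)[nH]c2ccccc12 | intermediate
16 | 2-hydroxy-6-(1H-indol-3-yl)-3-[2-(2-methylbut-3-en-2-yl)-1H-indol-3-yl]-5-(3-methylbut-2-en-1-yl)cyclohexa-2,5-diene-1,4-dione | C=CC(C)(C)c1[nH]c2ccccc2c1C1=C(O)C(=O)C(c2c[nH]c3ccccc23)=C(CC=C(C)C)C1=O | target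

**Step count and risks**

Total steps: 9. Longest linear sequence: 7 steps (steps 1, 3, 5, 6, 7, 8 and 9, from methyl indole-3-acetate 1); steps 2 and 4 prepare the two side branches.

Steps most likely to fail:

Step 6. Conjugate addition to the α-substituted, β-indolyl enone may be too slow or too reversible. Alkoxide may instead enolise the ketone at C3, or move the skipped diene of the prenyl side chain into conjugation. The fallback sets out from enone 9 and replaces the basic malonate addition by a Lewis-acid-promoted Mukaiyama–Michael addition of a neutral acetate equivalent. Enone 9 and 1-methoxy-1-(trimethylsilyloxy)ethene with TMSOTf (catalytic) in CH2Cl2 at −78 °C should form the C1–C6 bond irreversibly and give the silyl enol ether methyl 6-[2-(2-methylbut-3-en-2-yl)-1H-indol-3-yl]-4-(3-methylbut-2-en-1-yl)-3-(1-tosylindol-3-yl)-5-[(trimethylsilyl)oxy]hex-4-enoate F1. Mild aqueous acid work-up hydrolyses it to the keto ester methyl 6-[2-(2-methylbut-3-en-2-yl)-1H-indol-3-yl]-4-(3-methylbut-2-en-1-yl)-5-oxo-3-(1-tosylindol-3-yl)hexanoate F2. KOt-Bu in t-BuOH/THF then closes the C2–C3 bond by the same 6-(enolendo)-exo-trig Claisen acylation (the classical cyclisation of 5-oxo esters to cyclohexane-1,3-diones) to give 2-[2-(2-methylbut-3-en-2-yl)-1H-indol-3-yl]-4-(3-methylbut-2-en-1-yl)-5-(1-tosylindol-3-yl)cyclohexane-1,3-dione F3, which carries no ester at C1. Aqueous NaOH in dioxane removes the sulfonyl group and the sequence comes back to the route at dione 14.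

Step 8. The quinone oxidant may not stop at the resorcinol: oxidative cyclisation of the o-prenylphenol to a chromene, or oxidation of the free indoles, may compete with dehydrogenation. The fallback sets out from dione 14 and introduces the double bond by an anionic sulfinylation and thermal syn-elimination instead of hydride abstraction. The polyanion of 14 (LDA, 4.2 equiv, THF, −78 → −30 °C) is sulfinylated at the ring CH2 (C1) with methyl benzenesulfinate to give 5-(1H-indol-3-yl)-2-[2-(2-methylbut-3-en-2-yl)-1H-indol-3-yl]-4-(3-methylbut-2-en-1-yl)-6-(phenylsulfinyl)cyclohexane-1,3-dione F4. Warming F4 in toluene at 80–100 °C with trimethyl phosphite as sulfenic acid trap eliminates benzenesulfenic acid across C1–C6, and tautomerisation of the dienone comes back to the route at resorcinol 15.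

Step 9. Aerobic cobalt catalysis may over-oxidise the substrate: oxygenative cleavage of the 3-substituted indole rings, or cyclisation of the prenyl group onto the new hydroxyquinone. The fallback sets out from resorcinol 15 and brings in the C1 heteroatom as nitrogen by electrophilic substitution. Coupling of the phenolate of 15 with diazotised sulfanilic acid (aq. NaOH/THF, 0 °C) at C1, the only free ring position, should give the azo compound sodium 4-{(E)-[2,4-dihydroxy-6-(1H-indol-3-yl)-3-[2-(2-methylbut-3-en-2-yl)-1H-indol-3-yl]-5-(3-methylbut-2-en-1-yl)phenyl]diazenyl}benzenesulfonate F5. Reduction with Na2S2O4 cleaves it to 4-amino-5-(1H-indol-3-yl)-2-[2-(2-methylbut-3-en-2-yl)-1H-indol-3-yl]-6-(3-methylbut-2-en-1-yl)benzene-1,3-diol F6. Mild oxidation of this aminoresorcinol with aqueous FeCl3 (trivalent iron) in dilute HCl gives the quinone imine, whose hydrolysis in the same medium comes back to the route at target 16.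

**Further compounds**

F1 | step 6 | methyl 6-[2-(2-methylbut-3-en-2-yl)-1H-indol-3-yl]-4-(3-methylbut-2-en-1-yl)-3-(1-tosylindol-3-yl)-5-[(trimethylsilyl)oxy]hex-4-enoate (E/Z mixture, racemic) | COC(=O)CC(c1cn(S(=O)(=O)c2ccc(C)cc2)c2ccccc12)C(CC=C(C)C)=C(O[Si](C)(C)C)Cc1c(C(C)(C)C=C)[nH]c2ccccc12
F2 | step 6 | methyl 6-[2-(2-methylbut-3-en-2-yl)-1H-indol-3-yl]-4-(3-methylbut-2-en-1-yl)-5-oxo-3-(1-tosylindol-3-yl)hexanoate (diastereomer mixture) | COC(=O)CC(c1cn(S(=O)(=O)c2ccc(C)cc2)c2ccccc12)C(CC=C(C)C)C(=O)Cc1c(C(C)(C)C=C)[nH]c2ccccc12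
F3 | step 6 | 2-[2-(2-methylbut-3-en-2-yl)-1H-indol-3-yl]-4-(3-methylbut-2-en-1-yl)-5-(1-tosylindol-3-yl)cyclohexane-1,3-dione (diastereomer mixture) | O=C1CC(c2cn(S(=O)(=O)c3ccc(C)cc3)c3ccccc23)C(CC=C(C)C)C(=O)C1c1c(C(C)(C)C=C)[nH]c2ccccc12
F4 | step 8 | 5-(1H-indol-3-yl)-2-[2-(2-methylbut-3-en-2-yl)-1H-indol-3-yl]-4-(3-methylbut-2-en-1-yl)-6-(phenylsulfinyl)cyclohexane-1,3-dione (diastereomer mixture) | O=C1C(S(=O)c2ccccc2)C(c2c[nH]c3ccccc23)C(CC=C(C)C)C(=O)C1c1c(C(C)(C)C=C)[nH]c2ccccc12
F5 | step 9 | sodium 4-{(E)-[2,4-dihydroxy-6-(1H-indol-3-yl)-3-[2-(2-methylbut-3-en-2-yl)-1H-indol-3-yl]-5-(3-methylbut-2-en-1-yl)phenyl]diazenyl}benzenesulfonate | Oc1c(/N=N/c2ccc(S(=O)(=O)[O-])cc2)c(-c2c[nH]c3ccccc23)c(CC=C(C)C)c(O)c1-c1c(C(C)(C)C=C)[nH]c2ccccc12.[Na+]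
F6 | step 9 | 4-amino-5-(1H-indol-3-yl)-2-[2-(2-methylbut-3-en-2-yl)-1H-indol-3-yl]-6-(3-methylbut-2-en-1-yl)benzene-1,3-diol | Nc1c(O)c(-c2c(C(C)(C)C=C)[nH]c3ccccc23)c(O)c(CC=C(C)C)c1-c1c[nH]c2ccccc12
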